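Assumption: the target has no stereocentre, so no stereocontrol is planned; compounds 6, 7 and 10, which carry sp3 stereocentres on the way, are handled as racemates.

## Analysis of the target

Target 13 is 3,5,7,8-tetramethoxy-2-(2-methoxyphenyl)-4H-chromen-4-one: a benzo ring A fused to a 4-pyranone ring C, with an ortho-methoxyphenyl ring B on C2. There is no stereocentre and no double-bond geometry, so the problem is one of constitution and regiochemistry only. Ring A carries the 5,7,8-trioxygenation pattern with C6-H; closing ring C through the wrong phenolic oxygen would give the isomeric 5,6,7 pattern, so the oxygen that becomes O1 has to be defined unambiguously. Ring C is fully substituted, and its C3 methoxy group sits between the hindered C2 (ortho-substituted ring B) and the C4 carbonyl, which is peri to the 5-methoxy group. Of the five methyl ethers, the 5-methoxy group is the first to be lost to chelating Lewis acids, and C2 of the pyranone accepts hard nucleophiles with ring opening; late steps therefore have to avoid strong Lewis acids and hot alkoxide or hydroxide. The oxygen at C3 is the real difficulty, because the classical oxidative entries to 3-oxygenated flavones are unreliable when C5 is substituted. The plan rests on one feature: C3 lies between C2 (which bears ring B and O1) and the C4 carbonyl. Removing it contracts ring C to a furan and leaves a 2-aryl-3-oxybenzofuran, whose C2=C3 bond is an electron-rich enol ether that can take up a single carbon atom carrying a halogen, later exchanged for methoxy.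

## Retrosynthetic reasoning

**13 to 12.** The C3-OMe bond is cut first. C3 of a 4-pyranone is the α-carbon of a vinylogous ester and is not attacked by nucleophiles (they go to C2), so the ether is best made by metal-catalysed carbon-oxygen coupling of the C3 bromide 12. This reduces the five-ether problem to four ethers that are carried from the start plus one halide. The forward reaction has to exchange bromide for methoxide without letting free alkoxide add to C2.

**12 to 8 and 9.** The two skeletal bonds C2-C3 and C3-C4 are cut and C3 is removed together with its bromine. What remains closes formally to the benzofuran 8, in which C2 is unchanged and the old C4 has become the silyloxy-bearing C3. The cut is made here because both neighbours of C3 are then the two ends of one enol ether double bond, the natural partner for the electrophilic dihalocarbene available from 9 and base. One operation forms ring C at the right oxidation level and places a leaving group on C3, and the precursor is a five-membered heterocycle that closes by simple O-alkylation. The forward step must add the carbene only to C2=C3, open the cyclopropane in the ring-enlarging sense and release the silyl group from oxygen.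

**8 to 7.** The O-Si bond is cut. Silyl ether 8 is the enol derivative of ketone 7; silylation fixes the enol form, protects the easily autoxidised C2-H ketone, and supplies the group that leaves from oxygen when the carbonyl is regenerated in the key step.

**7 to 6.** The O1-C2 bond is cut, which leads back to a phenol and a benzylic α-bromo ketone within one molecule, compound 6. Ring closure is then an intramolecular ether synthesis onto a very reactive secondary bromide. This bond is chosen over C2-aryl or C3-C3a because both reacting groups derive from a single deoxybenzoin.

**6 to 5.** The C-Br bond is cut. The methylene group of 5 is flanked by a carbonyl and by ring B and is the only enolisable position, so halogenation through the enol is site-specific provided ring A is not attacked.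

**5 to 2 and 3 (via 4), and 2 to 1.** The aryl-carbonyl bond is cut. Arene 3 has two equivalent free positions, so acylation by 2 can give only ketone 4. In 4 the ortho methoxy group that is wedged between the acyl group and a neighbouring methoxy group is the one lost to the Lewis acid, which fixes the oxygen that becomes O1 and hence the 5,7,8 pattern. Acid chloride 2 comes from acid 1.

## Alternatives that were turned down

**Alternative 1:** The bond between C2 and ring B is disconnected, and ring B is delivered intramolecularly from a formaldehyde acetal that links O3 of a chromone to the oxygen of a 2-bromophenol.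
- Forward key step: 3-[(2-bromophenoxy)methoxy]-5,7,8-trimethoxy-4H-chromen-4-one A2 is treated with Pd(OAc)2, PCy3·HBF4, K2CO3 and pivalic acid. Carboxylate-assisted palladation of the chromone C2-H and reductive elimination would close a seven-membered dioxepine and give the methylene-bridged 3,2'-dioxyflavone A1.
- For it: the tether guarantees arylation at C2, both oxygens (O3 and O2') are in place before the C-C bond is made, and C3 never has to be oxygenated late. On that last point it is stronger than the chosen route.
- Against it: A2 already contains the complete 3-oxygenated 5,7,8-trimethoxychromone, so the hardest part of the target must be solved first by other means. The unsymmetrical O,O-acetal between an enolic hydroxyl and a phenol is awkward to assemble cleanly. After the coupling the acetal has to be cleaved with acid without touching the labile 5-methoxy group, and the two liberated hydroxyls then have to be methylated.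
- Comparison: tether on, tether off and double methylation add three operations that contribute nothing to the skeleton. The chosen route carries ring B with its ether from the first step and needs a single transition-metal step.

**Alternative 2:** The C3-C4 bond is disconnected by a reductive coupling of two aldehydes.
- Forward key step: rac-2-[1-(2-methoxyphenyl)-2-oxoethoxy]-3,4,6-trimethoxybenzaldehyde A4 is reduced with SmI2 in THF. The two ketyl radicals would couple and close ring C as the cis-3,4-diol A3.
- For it: the conditions are mild, six-membered pinacol closures are reliable, and C3 is oxygenated from the moment the ring forms. That is an advantage over the late C-O coupling of the chosen route.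
- Against it: A4 contains an α-aryloxy-α-aryl acetaldehyde, whose doubly activated α-hydrogen invites enolisation and β-elimination of the phenoxide. Making A4 means alkylating a phenol that is flanked on both sides with a secondary benzylic electrophile. Three stereocentres are created only to be destroyed. A3 is four oxidation-state units below the flavone level, so two carbinol oxidations with tautomerisation and a final methylation must follow, with a benzylic C2-H ether exposed to the oxidants.
- Comparison: the chosen ring enlargement is redox-neutral, creates no lasting stereocentre and reaches the pyranone directly. It is clearly shorter.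

**Alternative 3:** Three bonds (C4a-C4, C4-C3 and O1-C2) are disconnected at once, which leads to 6-iodo-2,3,5-trimethoxyphenol A6, CO and 1-ethynyl-2-methoxybenzene A7.
- Forward key step: PdCl2(PPh3)2 in Et2NH under CO would give the ortho-hydroxyaryl ynone by carbonylative alkynylation, and amine-mediated 6-endo addition of the phenol would close ring C to the flavone A5.
- For it: this is the most convergent proposal. It forms more bonds in one flask than the chosen key step, and A7 is a simple alkyne. On convergence it is stronger.
- Against it: A5 has hydrogen at C3, so the oxygen that defines the target still has to be introduced afterwards by a separate C3 oxidation and a methylation, on a hindered and electron-rich flavone. A6 has to be made by iodination ortho to the hydroxyl of a phenol whose para position, lying between two methoxy groups, is at least as reactive. The ynone can also close 5-exo to an aurone, and direct alkynylation without CO uptake leads to a benzofuran.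
- Comparison: the chosen route has a longer linear sequence to the heterocycle, but C3 arrives already bearing a leaving group, and the ring A pattern comes from a symmetric arene instead of from a regioselective halogenation.

Key step: step 5

## Route

Step 1
Reactants: 1 2-methoxyphenylacetic acid
Product: 2 2-methoxyphenylacetyl chloride
Conditions: (COCl)2, DMF (cat.), CH2Cl2, 0 °C to rt; concentrate, use crude
Reagents that add atoms: oxalyl chloride, O=C(Cl)C(=O)Cl
Why: Acid chloride formation through the Vilsmeier-type chloroiminium species made from DMF; the by-products are gases and the anisole ring and benzylic CH2 are inert.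

Step 2
Reactants: 2 2-methoxyphenylacetyl chloride; 3 1,2,3,5-tetramethoxybenzene
Product: 5 1-(2-hydroxy-3,4,6-trimethoxyphenyl)-2-(2-methoxyphenyl)ethan-1-one, via tetramethoxy deoxybenzoin 4 (not isolated)
Conditions: AlCl3 (2.5 equiv), Et2O, 0 °C to reflux; then 1 M HCl
Reagents that add atoms: none
Why: Friedel-Crafts acylation at one of the two equivalent free positions of 3 (each ortho to two methoxy groups and para to a third) gives only 4, which is deactivated against a second acylation. The aluminium chelate of 4 then loses the methyl group of the ortho methoxy that is buttressed between the acyl group and the neighbouring methoxy group, the well-established selective ortho-demethylation of 2,3,4,6-tetramethoxyphenyl ketones; the unchelated ether of ring B is not touched in ether solvent.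

Step 3
Reactants: 5 1-(2-hydroxy-3,4,6-trimethoxyphenyl)-2-(2-methoxyphenyl)ethan-1-one
Product: 6 rac-2-bromo-1-(2-hydroxy-3,4,6-trimethoxyphenyl)-2-(2-methoxyphenyl)ethan-1-one
Conditions: CuBr2 (2 equiv), EtOAc-CHCl3, reflux
Reagents that add atoms: CuBr2, [Cu+2].[Br-].[Br-]
Why: α-Bromination of a ketone with CuBr2 runs through the copper-bound enol and is the classical way to halogenate ortho-hydroxyaryl ketones on the side chain without nuclear bromination. The benzylic CH2 is the only enolisable position; the new stereocentre is racemic and is removed in step 4.

Step 4
Reactants: 6 rac-2-bromo-1-(2-hydroxy-3,4,6-trimethoxyphenyl)-2-(2-methoxyphenyl)ethan-1-one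
Product: 8 tert-butyl{[4,6,7-trimethoxy-2-(2-methoxyphenyl)-1-benzofuran-3-yl]oxy}dimethylsilane, via benzofuranone 7 (not isolated)
Conditions: DBU (2.5 equiv), THF, 0 °C to rt, Ar; then TBSCl, rt
Reagents that add atoms: tert-butyldimethylsilyl chloride (TBSCl), CC(C)(C)[Si](C)(C)Cl
Why: The phenoxide displaces the benzylic α-keto bromide in a 5-exo-tet intramolecular Williamson etherification to give 7. Its C2-H is strongly acidic because the conjugate base is an aromatic benzofuran-3-olate, which the hard silyl chloride captures on oxygen (silyl enol ether formation). Working in one flask under argon avoids isolating the autoxidation-prone ketone, and the C2 stereocentre disappears.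

Step 5
Reactants: 8 tert-butyl{[4,6,7-trimethoxy-2-(2-methoxyphenyl)-1-benzofuran-3-yl]oxy}dimethylsilane; 9 bromoform
Product: 12 3-bromo-5,7,8-trimethoxy-2-(2-methoxyphenyl)-4H-chromen-4-one, via dibromocyclopropane 10 (not isolated), via silyloxybenzopyrylium bromide 11 (not isolated)
Conditions: CHBr3 (3 equiv), KOt-Bu (4 equiv, in portions), toluene-hexane, −20 °C to rt
Reagents that add atoms: none
Why: KOt-Bu deprotonates CHBr3 and the anion loses bromide to give singlet dibromocarbene, an electrophile that adds in a concerted [2+1] fashion to the most electron-rich π bond of 8, the C2=C3 enol ether bond that carries O1 on one carbon and the silyloxy group on the other, giving the cis-fused cyclopropane 10. In 10 the bromide that lies syn to the five-membered ring ionises while the shared C2-C3 σ bond opens in a disrotatory two-electron electrocyclic process, and the cation formed is not a simple allyl cation but the aromatic 4-silyloxybenzopyrylium ion of 11, stabilised by O1, the silyloxy oxygen and ring B, which is the driving force. Bromide or tert-butoxide then takes the silyl group from oxygen and leaves the C4 carbonyl of 12. The closest known reaction types are the dihalocarbene ring enlargement of silyl enol ethers of cyclic ketones to 2-halo enones (including benzo-fused five-membered ketones) and the Ciamician-Dennstedt enlargement of indoles and benzofurans. Ring C is not closed by a cyclisation: the three-membered ring is closed by cheletropic addition, and the six-membered ring arises when the bond shared by the three- and five-membered rings is cut, so the new carbon becomes C3 between C2 and C4 with two new skeletal bonds, C2-C3 and C3-C4. No stereocentre remains, since the two of 10 are cis by necessity and vanish on opening. The step needs chemoselectivity for C2=C3 over rings A and B and over the product; the doubly oxygen-substituted double bond is far more nucleophilic than any arene position, and the enone of 12 is electron-poor and does not take up a second carbene. The silyl ether has to outlast the alkoxide until the carbene has added, which is why the bulky TBS group, a non-polar medium and low temperature are used.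

Step 6
Reactants: 12 3-bromo-5,7,8-trimethoxy-2-(2-methoxyphenyl)-4H-chromen-4-one
Product: 13 3,5,7,8-tetramethoxy-2-(2-methoxyphenyl)-4H-chromen-4-one
Conditions: Pd2(dba)3 (2.5 mol %), tBuBrettPhos (6 mol %), Cs2CO3, MeOH (5 equiv), toluene, 70 °C
Reagents that add atoms: methanol, CO
Why: Buchwald-type palladium-catalysed C-O coupling: zerovalent palladium inserts into the C3-Br bond, which behaves as a heteroaryl bromide, bromide is exchanged for methoxide, and the bulky biarylphosphine forces reductive elimination ahead of β-hydride elimination. Carbonate keeps the concentration of free methoxide low, so conjugate attack at C2 with ring opening and ring contraction, the usual fate of 3-halochromones in hot alkoxide, is held back.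

## Compound list

1 | 2-methoxyphenylacetic acid | COc1ccccc1CC(=O)O | starting material
2 | 2-methoxyphenylacetyl chloride | COc1ccccc1CC(=O)Cl | intermediate
3 | 1,2,3,5-tetramethoxybenzene | COc1cc(OC)c(OC)c(OC)c1 | starting material
4 | 2-(2-methoxyphenyl)-1-(2,3,4,6-tetramethoxyphenyl)ethan-1-one | COc1ccccc1CC(=O)c1c(OC)cc(OC)c(OC)c1OC | intermediate (not isolated)
5 | 1-(2-hydroxy-3,4,6-trimethoxyphenyl)-2-(2-methoxyphenyl)ethan-1-one | COc1ccccc1CC(=O)c1c(OC)cc(OC)c(OC)c1O | intermediate
6 | rac-2-bromo-1-(2-hydroxy-3,4,6-trimethoxyphenyl)-2-(2-methoxyphenyl)ethan-1-one (racemic) | COc1ccccc1C(Br)C(=O)c1c(OC)cc(OC)c(OC)c1O | intermediate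
7 | rac-4,6,7-trimethoxy-2-(2-methoxyphenyl)-1-benzofuran-3(2H)-one (racemic) | COc1ccccc1C1Oc2c(OC)c(OC)cc(OC)c2C1=O | intermediate (not isolated)
8 | tert-butyl{[4,6,7-trimethoxy-2-(2-methoxyphenyl)-1-benzofuran-3-yl]oxy}dimethylsilane | COc1ccccc1-c1oc2c(OC)c(OC)cc(OC)c2c1O[Si](C)(C)C(C)(C)C | intermediate
9 | bromoform | BrC(Br)Br | starting material
10 | rac-1,1-dibromo-6b-[(tert-butyldimethylsilyl)oxy]-3,4,6-trimethoxy-1a-(2-methoxyphenyl)-1a,6b-dihydro-1H-cyclopropa[b][1]benzofuran (racemic; the cis ring fusion is the only possible one) | COc1ccccc1C12Oc3c(OC)c(OC)cc(OC)c3C1(O[Si](C)(C)C(C)(C)C)C2(Br)Br | intermediate (not isolated)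
11 | 3-bromo-4-[(tert-butyldimethylsilyl)oxy]-5,7,8-trimethoxy-2-(2-methoxyphenyl)chromenylium bromide | COc1ccccc1-c1[o+]c2c(OC)c(OC)cc(OC)c2c(O[Si](C)(C)C(C)(C)C)c1Br.[Br-] | intermediate (not isolated)
12 | 3-bromo-5,7,8-trimethoxy-2-(2-methoxyphenyl)-4H-chromen-4-one | COc1ccccc1-c1oc2c(OC)c(OC)cc(OC)c2c(=O)c1Br | intermediate
13 | 3,5,7,8-tetramethoxy-2-(2-methoxyphenyl)-4H-chromen-4-one | COc1ccccc1-c1oc2c(OC)c(OC)cc(OC)c2c(=O)c1OC | target

## Step count and steps at risk

Total step count: 6. Longest linear sequence: 6 steps (1 to 13).

**Step 5 (key step).**
- What may go wrong: removal of the silyl group by the alkoxide before the carbene has added. The free cyclopropanolate would then open toward the exocyclic bond (transfer of a dibromomethyl group to C2) instead of enlarging the ring. The carbene may also be consumed by tert-butoxide, leaving the conversion incomplete.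
- Fallback: the ring enlargement is abandoned and ring C is built by acyl transfer with the C3 oxygen already in place. The fallback sets out from 3 and returns at 13.
  - Friedel-Crafts acylation of 3 with methoxyacetyl chloride (AlCl3, Et2O), again with loss of the buttressed ortho methyl group, should give 1-(2-hydroxy-3,4,6-trimethoxyphenyl)-2-methoxyethan-1-one F1.
  - O-Acylation with 2-methoxybenzoyl chloride in pyridine should give 3,5,6-trimethoxy-2-(methoxyacetyl)phenyl 2-methoxybenzoate F2.
  - Baker-Venkataraman rearrangement (KOH, pyridine, 50 °C) should move the aroyl group to carbon and give 1-(2-hydroxy-3,4,6-trimethoxyphenyl)-2-methoxy-3-(2-methoxyphenyl)propane-1,3-dione F3.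
  - Acid-catalysed cyclodehydration (H2SO4 cat., AcOH) closes ring C to 13.

**Step 2.**
- What may go wrong: the one-pot Lewis acid treatment may remove more than one methyl group or remove the wrong ortho group if the chelate is heated too long. The acid chloride may also acylate its own ortho-methoxy oxygen and lactonise before it meets the arene.
- Fallback: carbon-carbon bond formation is separated from the ether cleavage and a nitrile is used as the electrophile. The fallback sets out from 3, returns at 4 and then goes on to 5.
  - Hoesch acylation of 3 with 2-methoxyphenylacetonitrile (N#CCc1ccccc1OC; ZnCl2, HCl gas, Et2O, 0 °C) should give 2-(2-methoxyphenyl)-1-(2,3,4,6-tetramethoxyphenyl)ethan-1-iminium chloride F4.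
  - Hydrolysis in hot water gives 4 as an isolated compound.
  - A separate chelation-controlled demethylation with BCl3 (CH2Cl2, −78 to 0 °C) gives 5.

**Step 3.**
- What may go wrong: electrophilic bromination of ring A at its one free position, which is para to the hydroxyl and ortho to two methoxy groups, may compete with bromination through the enol. A second bromination is possible if cyclisation starts in the flask.
- Fallback: the enol is made first, so that the halogen can only enter at the side chain. The fallback sets out from 5 and returns at 7, which is silylated as in step 4.
  - Double silylation (TBSOTf, Et3N, CH2Cl2, 0 °C) should give tert-butyl({2-[(Z)-1-{[tert-butyl(dimethyl)silyl]oxy}-2-(2-methoxyphenyl)ethenyl]-3,5,6-trimethoxyphenyl}oxy)dimethylsilane F5; the enol ether geometry is of no consequence.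
  - NBS in THF at −78 °C attacks the silyl enol ether far faster than the arene and should give rac-2-bromo-1-{2-[(tert-butyldimethylsilyl)oxy]-3,4,6-trimethoxyphenyl}-2-(2-methoxyphenyl)ethan-1-one F6.
  - CsF in DMF frees the phenoxide, which closes to 7.

**Step 6.**
- What may go wrong: β-hydride elimination from the palladium methoxide leads to loss of bromine by reduction. Oxidative addition at the bromide, flanked by ring B and the carbonyl, may be slow. Conjugate attack of methoxide at C2 opens the pyranone.
- Fallback: the oxygen is introduced through boron under acetate base and methylated afterwards. The fallback sets out from 12 and returns at 13.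
  - Miyaura borylation (PdCl2(dppf), B2pin2, KOAc, dioxane, 80 °C) should give 5,7,8-trimethoxy-2-(2-methoxyphenyl)-3-(4,4,5,5-tetramethyl-1,3,2-dioxaborolan-2-yl)-4H-chromen-4-one F7.
  - Oxidation with NaBO3·4H2O in THF-water should give 3-hydroxy-5,7,8-trimethoxy-2-(2-methoxyphenyl)-4H-chromen-4-one F8.
  - Methylation (iodomethane, K2CO3, acetone) gives 13.

## Further compounds

F1 | step 5 | 1-(2-hydroxy-3,4,6-trimethoxyphenyl)-2-methoxyethan-1-one | COCC(=O)c1c(OC)cc(OC)c(OC)c1O
F2 | step 5 | 3,5,6-trimethoxy-2-(methoxyacetyl)phenyl 2-methoxybenzoate | COCC(=O)c1c(OC)cc(OC)c(OC)c1OC(=O)c1ccccc1OC
F3 | step 5 | 1-(2-hydroxy-3,4,6-trimethoxyphenyl)-2-methoxy-3-(2-methoxyphenyl)propane-1,3-dione (racemic, enolisable) | COc1ccccc1C(=O)C(OC)C(=O)c1c(OC)cc(OC)c(OC)c1O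
F4 | step 2 | 2-(2-methoxyphenyl)-1-(2,3,4,6-tetramethoxyphenyl)ethan-1-iminium chloride | COc1ccccc1CC(=[NH2+])c1c(OC)cc(OC)c(OC)c1OC.[Cl-]
F5 | step 3 | tert-butyl({2-[(Z)-1-{[tert-butyl(dimethyl)silyl]oxy}-2-(2-methoxyphenyl)ethenyl]-3,5,6-trimethoxyphenyl}oxy)dimethylsilane | COc1ccccc1/C=C(\O[Si](C)(C)C(C)(C)C)c1c(OC)cc(OC)c(OC)c1O[Si](C)(C)C(C)(C)C
F6 | step 3 | rac-2-bromo-1-{2-[(tert-butyldimethylsilyl)oxy]-3,4,6-trimethoxyphenyl}-2-(2-methoxyphenyl)ethan-1-one | COc1ccccc1C(Br)C(=O)c1c(OC)cc(OC)c(OC)c1O[Si](C)(C)C(C)(C)C
F7 | step 6 | 5,7,8-trimethoxy-2-(2-methoxyphenyl)-3-(4,4,5,5-tetramethyl-1,3,2-dioxaborolan-2-yl)-4H-chromen-4-one | COc1ccccc1-c1oc2c(OC)c(OC)cc(OC)c2c(=O)c1B1OC(C)(C)C(C)(C)O1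
F8 | step 6 | 3-hydroxy-5,7,8-trimethoxy-2-(2-methoxyphenyl)-4H-chromen-4-one | COc1ccccc1-c1oc2c(OC)c(OC)cc(OC)c2c(=O)c1O
A1 | alternative 1 | 3-O,2'-O-methylene-bridged 3,2'-dihydroxy-5,7,8-trimethoxyflavone | COc1cc(OC)c2c(=O)c3OCOc4ccccc4-c3oc2c1OC
A2 | alternative 1 | 3-[(2-bromophenoxy)methoxy]-5,7,8-trimethoxy-4H-chromen-4-one | COc1cc(OC)c2c(=O)c(OCOc3ccccc3Br)coc2c1OC
A3 | alternative 2 | rac-(2,3-trans,3,4-cis)-5,7,8-trimethoxy-2-(2-methoxyphenyl)chromane-3,4-diol | COc1ccccc1[C@H]1Oc2c(OC)c(OC)cc(OC)c2[C@H](O)[C@@H]1O
A4 | alternative 2 | rac-2-[1-(2-methoxyphenyl)-2-oxoethoxy]-3,4,6-trimethoxybenzaldehyde | COc1ccccc1C(C=O)Oc1c(OC)c(OC)cc(OC)c1C=O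
A5 | alternative 3 | 5,7,8-trimethoxy-2-(2-methoxyphenyl)-4H-chromen-4-one | COc1ccccc1-c1cc(=O)c2c(OC)cc(OC)c(OC)c2o1
A6 | alternative 3 | 6-iodo-2,3,5-trimethoxyphenol | COc1cc(OC)c(I)c(O)c1OC
A7 | alternative 3 | 1-ethynyl-2-methoxybenzene | COc1ccccc1C#C
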